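A direct plan would couple the phenoxide of 2,4-dibromophenol 1 with 5-bromo-2-fluorobenzaldehyde A1 by SNAr to give aldehyde A2, turn CHO into OH by peracid (Dakin-type) oxidation to phenol A3, and finish with a double bromination (numbering: ring A is the phenol ring with C1 OH, C2 O-aryl, C3 H, C4 to C6 Br; ring B is the 2,4-dibromophenyl ring, C1' to C6').
Weak point 1, the ether-forming SNAr: a hindered, weakly nucleophilic dibromophenoxide would have to displace fluoride from a ring activated by a single formyl group, hot and in base, where the aldehyde itself is at risk.
Weak point 2, the excision of the formyl carbon: this carbon serves only as an activator, its removal is a redox detour that builds no bond of the target, and hydride migration (to the benzoic acid) would compete with aryl migration.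
Weak point 3, the closing bromination: the last bromine would have to enter C6, squeezed between OH and Br, and the reaction would have to stop there while C3 and C6' are still open.

**Retrosynthetic overview**
Ring A is read as the enol form of an α-aryloxy ketone: C1–OH is the carbonyl carbon and C2–O(aryl) the α-carbon of a cyclohexanone.
Key disconnection: the aromaticity of ring A and its three C–Br bonds (C4, C5, C6) are taken apart together in one brominative aromatization, and the ether bond is then cut at sp3 carbon (SN2 of 1 on 2-chlorocyclohexanone 2, giving ketone 3).
Ring order: ring B is bought aromatic; ring A is carried saturated and aromatized in the last step.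
The design needs no SNAr and no formyl activator (the carbonyl that activates the substitution becomes the phenol oxygen, so nothing is excised), and the crowded C6 bromine is placed on sp3 carbon by enol bromination before the ring is aromatic.

Key step: step 2

Remark: the target is achiral; 3 and 4 are racemic and lose their only stereocentre on aromatization.

Step 1
Reactants: 1 2,4-dibromophenol; 2 2-chlorocyclohexan-1-one
Product: 3 2-(2,4-dibromophenoxy)cyclohexan-1-one (racemic)
Conditions: K2CO3 (1.5 equiv), KI (0.1 equiv), acetone, reflux, 24 h
Reagents that add atoms: none
Why: Williamson-type SN2 etherification at an α-halo ketone, whose carbonyl group accelerates displacement at C2 so that even the hindered, weakly basic 2,4-dibromophenoxide (formed by K2CO3, with iodide as Finkelstein catalyst) should substitute faster than the chloroketone enolizes towards Favorskii products, while the aryl bromides are inert without a transition metal; the new stereocentre C2 is formed racemic and is erased in step 2.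

Step 2
Reactants: 3 2-(2,4-dibromophenoxy)cyclohexan-1-one
Product: 7 2,3,4-tribromo-6-(2,4-dibromophenoxy)phenol, via tribromoketone 4 (not isolated), via bromophenol 5 (not isolated), via dibromophenol 6 (not isolated)
Conditions: Br2 (3.05 equiv), AcOH, 20 °C, 2 h; then 90 °C, 3 h; then Br2 (2.1 equiv), 20→50 °C, dark; aq NaHSO3; recrystallise
Reagents that add atoms: bromine, BrBr
Why: Acid-catalysed enol bromination should replace all three α-hydrogens of 3 (C6 twice, C2 once) to give 4, which on warming should lose two HBr by enolization and ionization of the α-bromides and tautomerize to phenol 5; this is the halogenation–dehydrohalogenation aromatization by which 2,2,6-trihalo- and 2,2,6,6-tetrahalocyclohexanones are turned into 2-halo- and 2,6-dihalophenols, followed in the same flask by ordinary phenol bromination through 6. No ring is closed: the existing six-membered carbocycle is aromatized, its carbonyl oxygen becoming the phenol OH at C1 and its α-carbon the ether carbon C2. No stereocentre is created, the racemic centre of 3 disappears and the target is achiral. The selectivity needed is positional: the C6 bromine is fixed on sp3 carbon before the ring is aromatic, the fourth bromine should enter C4 (para to the free OH, the only ortho/para position left), and the fifth should enter C5, para to the ether oxygen, in preference to C3 (ortho to the bulky aryloxy group) and to C6' of ring B (meta to two bromines, on a ring that shares its ether oxygen with electron-poor ring A). The order of α-bromination, HBr loss and nuclear bromination should not matter, because any 2-aryloxyphenol formed early would be brominated at the same C4 and C6 positions, so the manifold should converge on 7 once five equivalents of Br2 are consumed.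

**Compound list**
1 | 2,4-dibromophenol | Oc1ccc(Br)cc1Br | starting material
2 | 2-chlorocyclohexan-1-one (racemic) | O=C1CCCCC1Cl | starting material
3 | 2-(2,4-dibromophenoxy)cyclohexan-1-one (racemic) | O=C1CCCCC1Oc1ccc(Br)cc1Br | intermediate
4 | 2,6,6-tribromo-2-(2,4-dibromophenoxy)cyclohexan-1-one (racemic) | O=C1C(Br)(Br)CCCC1(Br)Oc1ccc(Br)cc1Br | intermediate (not isolated)
5 | 2-bromo-6-(2,4-dibromophenoxy)phenol | Oc1c(Br)cccc1Oc1ccc(Br)cc1Br | intermediate (not isolated)
6 | 2,4-dibromo-6-(2,4-dibromophenoxy)phenol | Oc1c(Br)cc(Br)cc1Oc1ccc(Br)cc1Br | intermediate (not isolated)
7 | 2,3,4-tribromo-6-(2,4-dibromophenoxy)phenol, also named 4,5,6-tribromo-2-(2,4-dibromophenoxy)phenol; achiral | Oc1c(Oc2ccc(Br)cc2Br)cc(Br)c(Br)c1Br | target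

Total step count: 2. Longest linear sequence: 2 steps. The route has only two steps, so both are ranked.

**Most likely to fail, first: step 2 (key step).** Four processes could spoil it:
- Bromine could add across the enol-ether C2=C3 double bond of a transient 2-aryloxycyclohexenone and end up at C3.
- The fifth bromine could enter C3 or C6' of ring B instead of the crowded C5.
- Acetolysis at the α-bromo ether carbon C2 could cost the aryloxy group.
- Acid could cyclodehydrate the ketone onto ring B.

The fallback gives up the aromatization and carries the C5 bromine in a building block, so that only the two OH-directed positions have to be brominated. It sets out from 1 and comes back to the route at 7. Phenol 1 would be O-arylated with (4-bromo-2-methoxyphenyl)boronic acid under Chan–Lam conditions (Cu(OAc)2, pyridine, 4 Å molecular sieves, CH2Cl2, air, 20 °C), which leave aryl bromides untouched, to give 4-bromo-1-(2,4-dibromophenoxy)-2-methoxybenzene F1. Demethylation with BBr3 (CH2Cl2, −78→0 °C) should give phenol A3. Bromination (Br2, 2.1 equiv, AcOH, 20→40 °C) should then proceed through 4,5-dibromo-2-(2,4-dibromophenoxy)phenol F2 to 7.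

**Second: step 1.** Enolization of chloroketone 2 with Favorskii-type rearrangement, self-condensation or loss of HCl could outrun the slow SN2 attack of the hindered phenoxide. The fallback replaces the α-halo ketone by an epoxide and adds the carbonyl afterwards. It sets out from 1 and comes back at 3. Phenol 1 would open cyclohexene oxide (Cs2CO3 cat., DMF, 100 °C) by anti SN2 attack to give racemic trans-2-(2,4-dibromophenoxy)cyclohexan-1-ol F3, which Dess–Martin periodinane (CH2Cl2, 20 °C) should oxidize to 3.

**Further compounds**
F1 | step 2 | 4-bromo-1-(2,4-dibromophenoxy)-2-methoxybenzene | COc1cc(Br)ccc1Oc1ccc(Br)cc1Br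
F2 | step 2 | 4,5-dibromo-2-(2,4-dibromophenoxy)phenol | Oc1cc(Br)c(Br)cc1Oc1ccc(Br)cc1Br
F3 | step 1 | trans-2-(2,4-dibromophenoxy)cyclohexan-1-ol (racemic, one enantiomer drawn) | O[C@@H]1CCCC[C@H]1Oc1ccc(Br)cc1Br
A1 | direct plan | 5-bromo-2-fluorobenzaldehyde | O=Cc1cc(Br)ccc1F
A2 | direct plan | 5-bromo-2-(2,4-dibromophenoxy)benzaldehyde | O=Cc1cc(Br)ccc1Oc1ccc(Br)cc1Br
A3 | direct plan | 5-bromo-2-(2,4-dibromophenoxy)phenol | Oc1cc(Br)ccc1Oc1ccc(Br)cc1Br
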